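The readings stem from a simulated flask with constants of no real substance.

If a flask is read long after side product A has overtaken the target, the target is a minority in what the asked share counts. The quantity to carry is therefore the moment of overtaking.

| setting | Tuesday's | zeta | gamma | eta |
|---|---|---|---|---|
| substrate | 0.40 M | 0.40 M | 0.40 M | 0.40 M |
| reagent | 2.4 equiv | 1.20 equiv | 1.20 equiv | 1.20 equiv |
| temperature | 30 °C | 30 °C | 55 °C | 5 °C |
| remark | run made earlier |  |  |  |
| time |  | 2.5 min | 2.5 min | 2.5 min |

- the flask with the highest share of target in all that became target or side product A or side product B ("all alike" if they lie within 1.5 percentage points) (zeta / gamma / eta / all alike)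
- share of target in all that became target or side product A or side product B, zeta
- share of target in all that became target or side product A or side product B, gamma
- share of target in all that became target or side product A or side product B, eta

- the earlier runs do not show what temperature does; that part of a forecast is a guess

- Tuesday's (time / s: target / %, side product A / %): 10.0: 3.5, 8.1; 15.0: 4.5, 14.1; 20.0: 4.2, 20.0; 25.0: 5.0, 26.2; 30.0: 4.6, 30.3

(scatter of a reading: 0.3 percentage points)

The target column rises at first, then stays near 4.58 % from the second row on, within the scatter. The column of side product A keeps climbing. Its first and last rows give a slope of 0.0111 /s as a fraction of the charge. Already in the first row, side product A stands higher than the target, so the overtaking lies before the readings. Extended backwards, the line meets the target's level at the crossing time, the moment at which c(side product A) passes c(target): 6.82 s, a reading with its scatter.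

The recipes are read at 2.5 min, which is 22.0 crossing times of Tuesday's flask. Taking the crossing as unmoved by the reagent, which is a guess, zeta at 30 °C is read far past it, and gamma is hotter still.

The forecast puts eta highest, with 9 % (4 % to 13 %) for zeta, 4 % (1 % to 9 %) for gamma and 28 % (11 % to 45 %) for eta, “assuming rates about four times slower” in the cold. That factor gives a crossing at 27.3 s, earlier than the reading.

The flasks give 6.35 % in zeta, 1.31 % in gamma and 53.6 % in eta, so eta ranks highest.

    substrate + reagent → intermediate A (k = 0.0200 /M/s, Ea = 47.0 kJ/mol)
    substrate ⇌ intermediate B (K = 0.730, k = 0.0230 /s, Ea = 71.0 kJ/mol, ΔH = −65.0 kJ/mol)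
    intermediate A → side product A (k = 0.00220 /s, Ea = 73.0 kJ/mol)
    reagent + intermediate A → side product B (k = 0.00340 /M/s, Ea = 49.0 kJ/mol)
    reagent + intermediate B → target (k = 0.0120 /M/s, Ea = 59.0 kJ/mol)
    2 substrate → homo dimer (k = 0.00400 /M/s, Ea = 53.0 kJ/mol)
    (constants at 5 °C)

Gamma is read far past its crossing: side product A at 69.9 % stands above the target at 1.01 %. The back reaction of intermediate B to substrate is the main reason for gamma's low share: the same run without that back reaction gives 92.6 % instead of 1.31 %. Eta, at 2.50 min, which is 22.0 of Tuesday's crossing times, has not reached its crossing: the target at 12.9 % stands above side product A at 7.51 %. The neighbour of eta with 0.16 M of substrate also stands before its crossing, with target 8.23 % above side product A 4.18 %, and its share is 61.3 %.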